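Take the earlier runs and box X in elm at its end between two lines.

| flask | X | D | L | remark | time | volume of the second phase over the first |
|---|---|---|---|---|---|---|
| violet | 0.40 M | 1.4 M | 0.020 M | run made earlier |  |  |
| ochre | 0.40 M | 2.2 M | 0.020 M | run made earlier |  |  |
| red | 0.20 M | 1 M | 0.020 M | run made earlier |  |  |
| birch | 0.40 M | 1.00 M | 0.0200 M |  | 80 min | 1.0 |
| elm | 0.40 M | 1.00 M | 0.0200 M |  | 20 min | 1.0 |
| oak | 0.40 M | 1.00 M | 0.0200 M |  | 40 min | 1.0 |

| run | time / min | E / % | Q / % | X / % |
|---|---|---|---|---|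
| violet | 1.00 | 1.2 | 1.1 | 96.3 |
| violet | 3.00 | 2.1 | 0 | 90.6 |
| violet | 6.00 | 8.9 | 0.6 | 87.5 |
| violet | 8.00 | 12.0 | 2.9 | 82.1 |
| violet | 12.0 | 20.8 | 2.4 | 73.7 |
| violet | 15.0 | 26.1 | 1.9 | 67.6 |
| ochre | 2.50 | 0 | 2.1 | 87.8 |
| ochre | 5.00 | 10.1 | 3.5 | 81.8 |
| ochre | 8.00 | 22.3 | 3.4 | 71.0 |
| ochre | 10.0 | 27.2 | 3.1 | 64.3 |
| ochre | 12.0 | 34.0 | 0.7 | 57.9 |
| ochre | 15.0 | 44.8 | 2.5 | 44.8 |
| red | 3.00 | 0.9 | 2.5 | 86.8 |
| red | 6.00 | 4.0 | 3.1 | 83.7 |
| red | 10.0 | 14.0 | 4.2 | 75.7 |
| red | 12.0 | 15.8 | 2.5 | 69.5 |
| red | 15.0 | 22.4 | 0 | 62.3 |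

(each reading ± 1 percentage point)

1. which of these there is most of at the end, counted by the X in it, birch (E / Q / X)
2. which of these there is most of at the end, counted by the X in it, elm (E / Q / X)
3. which of these there is most of at the end, counted by the X in it, oak (E / Q / X)
4. the largest of these amounts at the end, in percent of the X charged, birch
5. the largest of these amounts at the end, in percent of the X charged, elm
6. the largest of these amounts at the end, in percent of the X charged, oak

1. I treated L as a small correction. Violet's E, Q and X summed to 95.6% at its last reading, so I took L to hold back a share cL/cX of the charge, 5.00% in elm.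

2. I read the straight stretches. Red's fall of cX, divided by its cD, gave 0.00476 min⁻¹. That is the pull, the fall of cX per minute per unit of cD charged, a pseudo-first-order constant in D. Violet gave 0.00632 min⁻¹, more than red, and red held half the X.

3. Run back, red's straight line reached the level left after L's share only some time after the start, so I read a lag of 3.35 min from red and used it as an estimate.

4. From above: elm charges more X than red, so I expected red's pull to run slow for it. The line gave 75.2%.

5. From below: violet's pull with no lag gave 63.4%. Elm has violet's X, and with the lag the line rose to 68.7%.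

6. I committed to the middle for X in elm, 72.0%.

7. The forecast said E at 72% for birch, X at 74% for elm and X at 54% for oak, and of birch it wrote: “This is the least certain”. Its elm value lay inside my bracket, above my middle.

    Z ⇌ D, rate k1*([Z] - [D]/K1) per volume of the first phase (partition coefficient = 12.0, kL = 0.00490 s⁻¹)
    X + Z ⇌ Q (K = 0.890 L mol⁻¹, k = 1.40 L mol⁻¹ s⁻¹)
    Z + Q → E (k = 0.450 L mol⁻¹ s⁻¹)
    X + L → G (k = 0.0930 L mol⁻¹ s⁻¹)
    Z ⇌ J (K = 1.80, k = 0.0890 s⁻¹)

The largest amount at the end was E in birch at 66.5%, X in elm at 69.7% and X in oak at 49.8%. D in elm stood at 72.7% of its charge at 20.0 min. Put back through the same line, elm's own pull came to 0.00609 min⁻¹, above red's and below violet's. For oak, red's pull drew the upper line at 51.4%, and oak held 49.8% of X at 40.0 min.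

(All runs come from a simulation for an exercise; noise was put on by code.)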